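The theta flask cannot hold its seed of target plus what the epsilon flask made: at 110 min that sum is 0.0832 M, and the reading, 0.0654 M, is less than that.

| flask | starting material | coupling partner | target | time |
|---|---|---|---|---|
| epsilon | 0.150 M | 0.375 M |  |  |
| alpha | 0.220 M | 0.375 M |  |  |
| theta | 0.150 M | 0.375 M | 0.0450 M |  |
| eta | 0.150 M | 1.10 M |  |  |
| delta | 0.600 M | 1.50 M |  | 110 min |

- epsilon run (time / min: [target] / M): 4.4: 0.0035; 7.0: 0.0052; 11: 0.0078; 17: 0.0117; 28: 0.0181; 44: 0.0246; 69: 0.0324; 110: 0.0382
- alpha run (time / min: [target] / M): 4.4: 0.0055; 7.0: 0.0080; 11: 0.0118; 17: 0.0175; 28: 0.0263; 44: 0.0361; 69: 0.0468; 110: 0.0539
- theta run (time / min: [target] / M): 4.4: 0.0478; 7.0: 0.0492; 11: 0.0513; 17: 0.0536; 28: 0.0575; 44: 0.0613; 69: 0.0653; 110: 0.0654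
- eta run (time / min: [target] / M): 4.4: 0.0105; 7.0: 0.0164; 11: 0.0251; 17: 0.0353; 28: 0.0505; 44: 0.0643; 69: 0.0735; 110: 0.0747

(readings scatter by 4 × 10⁻⁴ M)

- Overall: starting material + coupling partner -> target.
- Constant volume, constant temperature.
- A reading of a species includes what of it is bound.
- "The second partner" is coupling partner.
- An order is taken over about fifteen percent of the charge, up and down.

1. apparent order in [starting material] of the starting rate, round the charge of the epsilon run (the rate where two percent of its starting material have turned into target) (one fixed amount of target, the same in the runs compared)
2. apparent order in [coupling partner] of the starting rate, round the charge of the epsilon run (the rate where two percent of its starting material have turned into target)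
3. target in the delta run at 110 min, as a share of the starting material charged

For whoever takes over the bench: the delta flask starts with 0.600 M of starting material and 1.50 M of coupling partner, and target forms from them, but target once made does not stay. We carry one number, the seed survival, which is the share of target present at the start that is still there at 110 min, read as the theta reading minus the epsilon reading, over the seed: 60.4%. This supposes that the seed leaves the making unchanged.

By our own reckoning, target made at the outset of the delta flask shows as 60.4% of itself at 110 min. Target made later has stood for a shorter time, so we take 60.4% as the low end of the share kept of what is made; it is not a figure for the yield, which also needs the amount made. Do not count target in the flask as banked: the theta seed kept 60.4% of itself.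

The forecast gives orders of 1.03 (0.85 to 1.2) in [starting material] and 1.05 (0.9 to 1.25) in [coupling partner], and 50% (38% to 62%) for delta, reasoning that “it runs about four times faster per starting material but dies early”.

The flask gives 1.1, 1.2 and 52.7%, each inside those ranges.

    2 coupling partner ⇌ reagent dimer, settled at all times (30.00 M⁻¹)
    starting material + reagent dimer → target + coupling partner (0.03576 M⁻¹ min⁻¹)
    starting material → decomposed substrate (0.004782 min⁻¹)
    target → decomposed product (0.004488 min⁻¹)

The forecast's value holds because target is lost to decomposed product: in the delta run without that loss the flask reaches 74.7% rather than 52.7%, which is higher than the forecast's upper end of 62%, so such a run would have made it wrong. Set against that run, the delta flask keeps 70.5% of the target it made, more than the theta seed's 60.4%.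

The runs were computed for an exercise; noise was put on by code.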